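**Retrosynthetic overview**
1. Target 22 is the C11–O ether of scopoletin with a trans-decalin: ring A (C1–C5, C10; axial 3-OH, gem-dimethyl C4) and ring B (C5–C10; C7=C8–CH3, C9–C11H2, C10–CH3). The ether is cut last (Mitsunobu) to diol 20 and scopoletin 21.
2. The strategy rests on ring B being (S)-carvone atom for atom: C=O is C9, C(CH3)= is C8, =CH is C7, CH2 is C6, the CH bearing isopropenyl is C5 (the isopropenyl carbon is C4 with one of its methyls), and the α′-CH2 is C10.
3. C9–C11 is cut by a [2,3]-Wittig–Still shift from a 7-oxygen; the C8=C9 alkene comes from the C9 ketone through its enol triflate, and the 7-OH from allylic hydroxylation. C3 is corrected by oxidation and K[HB(s-Bu)3] reduction in the pot that also removes the enone.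
4. Ring A is cut at C3–C4: hydrogen-atom transfer to the isopropenyl group, then 6-exo addition of the C4 radical to a C3 aldehyde. Ring B comes first (carvone), ring A second, and the coumarin is brought in intact.
5. The quaternary C10 comes from α′-methylation and then allylation of carvone; the allyl group is turned into the propanal chain.

Key step: step 5

Remark: drimane numbering (C1–C12) is used for the bicyclic compounds. Read from the SMILES, the target has the C10 methyl anti to H5 (trans-decalin), the 3-OH axial and cis to H5, and C11 on the face opposite the C10 methyl.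

**Step 1**
Reactants: 1 (S)-carvone
Product: 3 (5S,6R)-2,6-dimethyl-5-(prop-1-en-2-yl)cyclohex-2-en-1-one (trans-6-methylcarvone), via lithium dienolate of carvone 2 (not isolated)
Conditions: LiN(iPr)2, THF, −78 °C; MeI, −78 to 0 °C
Reagents that add atoms: iodomethane, CI
Why: Kinetic α′-deprotonation of the enone gives the cross-conjugated lithium dienolate 2, and its C-methylation (enolate alkylation) should occur mainly anti to the isopropenyl group; the configuration of the new C6 centre does not matter because it is enolised again in step 2.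

**Step 2**
Reactants: 3 trans-6-methylcarvone; 4 allyl bromide
Product: 6 (5R,6R)-2,6-dimethyl-6-(prop-2-en-1-yl)-5-(prop-1-en-2-yl)cyclohex-2-en-1-one, via lithium enolate of 6-methylcarvone 5 (not isolated)
Conditions: LiN(iPr)2, THF, −78 to 0 °C; 4, DMPU, −78 °C to rt
Reagents that add atoms: none
Why: Enolate alkylation of the tetrasubstituted lithium enolate 5 should take place on the face opposite the adjacent isopropenyl group, which sets the quaternary centre (future C10) with the three-carbon chain trans to the isopropenyl group and the methyl cis to it, as a trans ring fusion requires.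

**Step 3**
Reactants: 6 allyl methyl carvone
Product: 8 (5R,6R)-6-(3-hydroxypropyl)-2,6-dimethyl-5-(prop-1-en-2-yl)cyclohex-2-en-1-one, via alkyl(disiamyl)borane 7 (not isolated)
Conditions: Sia2BH (from BH3·SMe2 and 2-methylbut-2-ene), THF, 0 °C; Me3NO·2H2O, 65 °C; H2O
Reagents that add atoms: trimethylamine N-oxide, C[N+](C)(C)[O-]
Why: Brown hydroboration with the bulky dialkylborane should place boron on the terminal carbon of the monosubstituted alkene much faster than it attacks the hindered 1,1-disubstituted isopropenyl group or the neopentyl enone carbonyl, and amine N-oxide oxidation of the C–B bond avoids the alkaline peroxide that would epoxidise the enone; no stereocentre is formed.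

**Step 4**
Reactants: 8 primary alcohol
Product: 9 3-[(1R,6R)-1,3-dimethyl-2-oxo-6-(prop-1-en-2-yl)cyclohex-3-en-1-yl]propanal
Conditions: Dess–Martin periodinane, CH2Cl2, rt
Reagents that add atoms: none
Why: Dess–Martin oxidation of the primary alcohol stops at the aldehyde under neutral conditions that leave the enone and the isopropenyl group untouched; no stereocentre is formed.

**Step 5**
Reactants: 9 keto-aldehyde
Product: 12 (4aR,6R,8aR)-6-hydroxy-2,5,5,8a-tetramethyl-4a,5,6,7,8,8a-hexahydronaphthalen-1(4H)-one (trans-fused 3-equatorial alcohol), via C4 tertiary radical 10 (not isolated), via C3 alkoxyl radical 11 (not isolated)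
Conditions: Fe(acac)3 (1 equiv), PhSiH3 (2.5 equiv), degassed EtOH (0.02 M), 60 °C
Reagents that add atoms: none
Why: The iron hydride formed from Fe(acac)3, PhSiH3 and ethanol should transfer a hydrogen atom to the CH2 terminus of the electron-rich isopropenyl group to give the nucleophilic tertiary radical 10, which adds to the aldehyde carbon C3 to give alkoxyl radical 11; reduction of 11 by the divalent iron left by the first event and protonation by ethanol pull the reversible addition forward and return trivalent iron. The closest known reaction type is the Fe(acac)3/PhSiH3 hydrogen-atom-transfer reductive cyclisation of alkene-tethered ketones to cyclic alcohols, together with stannane-mediated 6-exo radical cyclisations onto aldehydes. Ring A is closed in the 6-exo-trig mode (C4 onto C3, oxygen outside the ring) through a chair transition state. The ring fusion is trans because C5 (from carvone) and C10 (from step 2) are already fixed with the chain and C4 trans-diequatorial on ring B; the new C3 centre is set by that chair with the carbonyl oxygen pseudo-equatorial (3R, equatorial OH expected), and because C3 is oxidised in step 6 its epimer would converge. The step needs hydrogen-atom transfer to the isopropenyl group and not to the enone alkene, which the poor match between an electron-poor trisubstituted enone and the electrophilic hydride donor should secure, and the C4 radical cannot reach an enone carbon without forming a four-membered ring.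

**Step 6**
Reactants: 12 hydroxy enone
Product: 13 (4aR,8aR)-2,5,5,8a-tetramethyl-4a,7,8,8a-tetrahydronaphthalene-1,6(4H,5H)-dione
Conditions: Dess–Martin periodinane, CH2Cl2, rt
Reagents that add atoms: none
Why: Dess–Martin oxidation of the secondary C3 alcohol to the ketone removes the C3 centre, so both C3 epimers converge, and does not touch the enone.

**Step 7**
Reactants: 13 enedione
Product: 15 (4aR,6S,8aR)-6-hydroxy-2,5,5,8a-tetramethyl-3,4,4a,5,6,7,8,8a-octahydronaphthalen-1-yl trifluoromethanesulfonate, via dipotassium alkoxide enolate 14 (not isolated)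
Conditions: K[HB(s-Bu)3] (2.3 equiv), THF, −78 to −20 °C; PhNTf2 (1.2 equiv), −78 to 0 °C; H2O
Reagents that add atoms: N-phenylbis(trifluoromethanesulfonimide), O=S(=O)(N(c1ccccc1)S(=O)(=O)C(F)(F)F)C(F)(F)F
Why: K[HB(s-Bu)3] should add hydride in the conjugate sense to the α-methyl, β-unsubstituted enone (as with carvone itself) to give the C8=C9 potassium enolate regiospecifically, and attack the hindered C3 ketone from the equatorial direction to give the axial alkoxide (3S, cis to H5), so that dianion 14 forms in one pot; PhNTf2 then triflates the enolate oxygen in preference to the neopentyl axial alkoxide, which is held as its borate.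

**Step 8**
Reactants: 15 enol triflate
Product: 16 (2S,4aS,8aS)-1,1,4a,6-tetramethyl-1,2,3,4,4a,7,8,8a-octahydronaphthalen-2-ol
Conditions: Pd(OAc)2 (5 mol %), PPh3, Et3N, HCO2H, DMF, 60 °C
Reagents that add atoms: none
Why: Palladium-catalysed formate reduction of an enol triflate: zerovalent palladium formed from Pd(OAc)2 and PPh3 inserts into the C9–O bond, formate exchange and loss of CO2 give the alkenylpalladium hydride, and reductive elimination leaves C9–H with the alkene fixed at C8=C9; no stereocentre is touched.

**Step 9**
Reactants: 16 alkene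
Product: 17 (2S,4aS,7S,8aS)-1,1,4a,6-tetramethyl-1,2,3,4,4a,7,8,8a-octahydronaphthalene-2,7-diol
Conditions: SeO2 (0.5 equiv), t-BuOOH, CH2Cl2, rt
Reagents that add atoms: tert-butyl hydroperoxide, CC(C)(C)OO (terminal oxygen source, passed on through selenium dioxide, O=[Se]=O)
Why: Selenium dioxide allylic hydroxylation (ene reaction followed by a [2,3]-sigmatropic shift): selenium should bond to C9 on the face opposite the axial C10 methyl and take the pseudo-axial H7 of that face, the ring CH2 at the more substituted alkene terminus being the usual site, and the suprafacial shift returns oxygen to C7 on the same face, which sets C7 (7S, OH cis to H5) and restores the C8=C9 alkene.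

**Step 10**
Reactants: 17 diol
Product: 18 (2S,4aS,7S,8aS)-1,1,4a,6-tetramethyl-7-[(tributylstannyl)methoxy]-1,2,3,4,4a,7,8,8a-octahydronaphthalen-2-ol
Conditions: KH (1.1 equiv), THF, 0 °C; Bu3SnCH2I (1.05 equiv), rt
Reagents that add atoms: tributyl(iodomethyl)stannane, CCCC[Sn](CCCC)(CCCC)CI
Why: Williamson etherification: of the two potassium alkoxides in equilibrium, the allylic C7 alkoxide is far more accessible than the axial C3 alkoxide flanked by the gem-dimethyl carbon, so one equivalent of the iodomethylstannane should alkylate O7 only; no stereocentre changes.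

**Step 11**
Reactants: 18 stannylmethyl ether
Product: 20 (2S,4aR,5S,8aS)-5-(hydroxymethyl)-1,1,4a,6-tetramethyl-1,2,3,4,4a,5,8,8a-octahydronaphthalen-2-ol, via lithiomethyl ether 19 (not isolated)
Conditions: n-BuLi (2.5 equiv), THF, −78 °C; H2O
Reagents that add atoms: none
Why: Wittig–Still [2,3]-sigmatropic rearrangement: after deprotonation of the C3 hydroxyl, tin–lithium exchange gives lithiomethyl ether 19, whose carbanion shifts suprafacially from the pseudo-axial O7 to C9 on the same face, so that the new C9 centre carries C11 anti to the C10 methyl (9S) and the alkene is moved regiospecifically to C7=C8.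

**Step 12**
Reactants: 20 diol; 21 scopoletin
Product: 22 7-{[(1S,4aS,6S,8aR)-6-hydroxy-2,5,5,8a-tetramethyl-1,4,4a,5,6,7,8,8a-octahydronaphthalen-1-yl]methoxy}-6-methoxy-2H-chromen-2-one (CNP0218138.1)
Conditions: PPh3, DIAD, THF, 0 °C to rt
Reagents that add atoms: none
Why: Mitsunobu etherification: the primary C11 alcohol is activated as its oxyphosphonium ion and displaced by the scopoletin phenoxide, while the axial neopentyl C3 alcohol is too hindered to react, and no stereocentre is involved.

**Compound list**
1 | (S)-carvone, (5S)-2-methyl-5-(prop-1-en-2-yl)cyclohex-2-en-1-one | CC1=CC[C@@H](CC1=O)C(C)=C | starting material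
2 | lithium dienolate of carvone (cross-conjugated, O–Li on C1, C1=C6) | CC1=CC[C@@H](C=C1O[Li])C(C)=C | intermediate
3 | (5S,6R)-2,6-dimethyl-5-(prop-1-en-2-yl)cyclohex-2-en-1-one (trans-6-methylcarvone) | C[C@H]1C(=O)C(C)=CC[C@@H]1C(C)=C | intermediate
4 | allyl bromide (3-bromoprop-1-ene) | C=CCBr | starting material
5 | lithium enolate of 6-methylcarvone (C1=C6, O–Li) | CC1=CC[C@H](C(C)=C)C(C)=C1O[Li] | intermediate
6 | (5R,6R)-2,6-dimethyl-6-(prop-2-en-1-yl)-5-(prop-1-en-2-yl)cyclohex-2-en-1-one (allyl trans to isopropenyl) | C=CC[C@@]1(C)C(=O)C(C)=CC[C@@H]1C(C)=C | intermediate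
7 | bis(3-methylbutan-2-yl){3-[(1R,6R)-1,3-dimethyl-2-oxo-6-(prop-1-en-2-yl)cyclohex-3-en-1-yl]propyl}borane | CC(C)C(C)B(CCC[C@@]1(C)C(=O)C(C)=CC[C@@H]1C(C)=C)C(C)C(C)C | intermediate
8 | (5R,6R)-6-(3-hydroxypropyl)-2,6-dimethyl-5-(prop-1-en-2-yl)cyclohex-2-en-1-one | OCCC[C@@]1(C)C(=O)C(C)=CC[C@@H]1C(C)=C | intermediate
9 | 3-[(1R,6R)-1,3-dimethyl-2-oxo-6-(prop-1-en-2-yl)cyclohex-3-en-1-yl]propanal | O=CCC[C@@]1(C)C(=O)C(C)=CC[C@@H]1C(C)=C | intermediate
10 | C4 tertiary radical from 9 (2-propyl radical on C5) | O=CCC[C@@]1(C)C(=O)C(C)=CC[C@@H]1[C](C)C | intermediate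
11 | C3 alkoxyl radical of the closed trans-decalin | O=C1C(C)=CC[C@@H]2C(C)(C)[C@H]([O])CC[C@]21C | intermediate
12 | (4aR,6R,8aR)-6-hydroxy-2,5,5,8a-tetramethyl-4a,5,6,7,8,8a-hexahydronaphthalen-1(4H)-one (trans-fused; 3-OH equatorial) | O=C1C(C)=CC[C@@H]2C(C)(C)[C@H](O)CC[C@]21C | intermediate
13 | (4aR,8aR)-2,5,5,8a-tetramethyl-4a,7,8,8a-tetrahydronaphthalene-1,6(4H,5H)-dione | O=C1C(C)=CC[C@@H]2C(C)(C)C(=O)CC[C@]21C | intermediate
14 | dipotassium C3 axial alkoxide / C8=C9 enolate | [K]OC1=C(C)CC[C@@H]2C(C)(C)[C@@H](O[K])CC[C@]21C | intermediate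
15 | (4aR,6S,8aR)-6-hydroxy-2,5,5,8a-tetramethyl-3,4,4a,5,6,7,8,8a-octahydronaphthalen-1-yl trifluoromethanesulfonate (3-OH axial) | O=S(=O)(OC1=C(C)CC[C@@H]2C(C)(C)[C@@H](O)CC[C@]21C)C(F)(F)F | intermediate
16 | (2S,4aS,8aS)-1,1,4a,6-tetramethyl-1,2,3,4,4a,7,8,8a-octahydronaphthalen-2-ol (C8=C9 alkene) | C1=C(C)CC[C@@H]2C(C)(C)[C@@H](O)CC[C@]21C | intermediate
17 | (2S,4aS,7S,8aS)-1,1,4a,6-tetramethyl-1,2,3,4,4a,7,8,8a-octahydronaphthalene-2,7-diol (7-OH cis to H5) | C1=C(C)[C@@H](O)C[C@@H]2C(C)(C)[C@@H](O)CC[C@]21C | intermediate
18 | (2S,4aS,7S,8aS)-1,1,4a,6-tetramethyl-7-[(tributylstannyl)methoxy]-1,2,3,4,4a,7,8,8a-octahydronaphthalen-2-ol | C1=C(C)[C@@H](OC[Sn](CCCC)(CCCC)CCCC)C[C@@H]2C(C)(C)[C@@H](O)CC[C@]21C | intermediate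
19 | O7-lithiomethyl ether, C3 lithium alkoxide | C1=C(C)[C@@H](OC[Li])C[C@@H]2C(C)(C)[C@@H](O[Li])CC[C@]21C | intermediate
20 | (2S,4aR,5S,8aS)-5-(hydroxymethyl)-1,1,4a,6-tetramethyl-1,2,3,4,4a,5,8,8a-octahydronaphthalen-2-ol (C11 anti to C10 methyl) | OC[C@H]1C(C)=CC[C@@H]2C(C)(C)[C@@H](O)CC[C@]21C | intermediate
21 | scopoletin (7-hydroxy-6-methoxy-2H-chromen-2-one) | COc1cc2ccc(=O)oc2cc1O | starting material
22 | 7-{[(1S,4aS,6S,8aR)-6-hydroxy-2,5,5,8a-tetramethyl-1,4,4a,5,6,7,8,8a-octahydronaphthalen-1-yl]methoxy}-6-methoxy-2H-chromen-2-one | COc1cc2ccc(=O)oc2cc1OC[C@H]1C(C)=CC[C@@H]2C(C)(C)[C@@H](O)CC[C@]21C | target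

**Step count and risks**
Total: 12 steps. Longest linear sequence: 12 steps, from (S)-carvone 1 to 22.

The three steps most likely to fail:

Step 5 (hydrogen-atom-transfer cyclisation). The C4 radical may be reduced to the isopropyl group before it cyclises. The addition to the aldehyde may also reverse by β-scission of the alkoxyl radical faster than that radical is reduced, or the aldehyde may be consumed by silane or ethanol. Fallback, setting out from alcohol 8: Markovnikov addition of dry HCl (CH2Cl2, −20 °C) to the isopropenyl group would give the tertiary chloride (5S,6R)-5-(2-chloropropan-2-yl)-6-(3-hydroxypropyl)-2,6-dimethylcyclohex-2-en-1-one F1. Dess–Martin oxidation would then give the chloro aldehyde 3-[(1R,6S)-6-(2-chloropropan-2-yl)-1,3-dimethyl-2-oxocyclohex-3-en-1-yl]propanal F2. Slow addition of Bu3SnH/AIBN in toluene at 110 °C would generate the same C4 radical by chlorine abstraction and close ring A in the 6-exo mode, with the stannane quenching the alkoxyl radical directly. The route is rejoined at 12.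

Step 9 (allylic hydroxylation). The ene reaction at the hindered C9 may be slow, hydrogen may be taken from the C12 methyl instead of C7, or the allylic alcohol may be oxidised further to the enone. Fallback, setting out from alkene 16: allylic oxidation with Rh2(cap)4 (dirhodium tetracaprolactamate) and t-BuOOH would give the enone (4aS,7S,8aS)-7-hydroxy-3,4a,8,8-tetramethyl-4a,5,6,7,8,8a-hexahydronaphthalen-2(1H)-one F3. Corey–Bakshi–Shibata reduction with the (R)-configured methyl oxazaborolidine and catecholborane, the catalyst being chosen to deliver hydride to C7 from the face of the C10 methyl, would then give diol 17, where the route is rejoined.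

Step 10 (site-selective etherification). Discrimination between the two hydroxyls may be lost, giving alkylation at O3 or at both oxygens, or alkylation of the hindered allylic alkoxide may be incomplete. Fallback, setting out from diol 17: heating with N,N-dimethylformamide dimethyl acetal (xylene, 140 °C) would exchange the allylic hydroxyl into an alkoxy(amino)carbene, whose [2,3]-sigmatropic shift delivers the carbon to C9 on the same face. This would give the amide (1S,4aS,6S,8aR)-6-hydroxy-N,N,2,5,5,8a-hexamethyl-1,4,4a,5,6,7,8,8a-octahydronaphthalene-1-carboxamide F4. Reduction with LiNH2BH3 (THF, 0 °C to rt) would give diol 20, where the route is rejoined; 18 and 19 are bypassed.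

**Further compounds**
F1 | step 5 | (5S,6R)-5-(2-chloropropan-2-yl)-6-(3-hydroxypropyl)-2,6-dimethylcyclohex-2-en-1-one | OCCC[C@@]1(C)C(=O)C(C)=CC[C@@H]1C(C)(C)Cl
F2 | step 5 | 3-[(1R,6S)-6-(2-chloropropan-2-yl)-1,3-dimethyl-2-oxocyclohex-3-en-1-yl]propanal | O=CCC[C@@]1(C)C(=O)C(C)=CC[C@@H]1C(C)(C)Cl
F3 | step 9 | (4aS,7S,8aS)-7-hydroxy-3,4a,8,8-tetramethyl-4a,5,6,7,8,8a-hexahydronaphthalen-2(1H)-one | C1=C(C)C(=O)C[C@@H]2C(C)(C)[C@@H](O)CC[C@]21C
F4 | step 10 | (1S,4aS,6S,8aR)-6-hydroxy-N,N,2,5,5,8a-hexamethyl-1,4,4a,5,6,7,8,8a-octahydronaphthalene-1-carboxamide | CN(C)C(=O)[C@H]1C(C)=CC[C@@H]2C(C)(C)[C@@H](O)CC[C@]21C
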